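**Retrosynthetic overview**
1. Target 6 is an aryl ketone ArC(=O)–CH2CH2–R. The C(=O)–CH2 bond is cut by a Rh-catalysed anti-Markovnikov hydroacylation of terminal alkene 4 with unprotected 2,6-dihydroxybenzaldehyde 5 (key step).
2. This replaces the usual route (protected 2,6-dialkoxyphenyllithium plus a C9 acyl or aldehyde partner, then oxidation and deprotection).
3. Alkene 4 is cut at the aryl–CH2 bond: B-alkyl Suzuki coupling of 4-bromo-2-methoxyphenol 3 with borane 2.
4. Borane 2 comes from mono-hydroboration of octa-1,7-diene 1 with 9-BBN.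
5. No ring is formed at any stage (both benzene rings are bought intact), and no protecting group is used.

**Assumptions**
- The target has no stereocentre and no stereogenic double bond; it is achiral, so "single enantiomer" means the one compound drawn and no stereocontrol is needed.
- Steps 1 and 3 are additions in which every atom of both partners ends up in the product, so they have no co-product.
- Borane 2 is not purified; it is carried forward as a crude concentrate and counted as a step of its own.

**Route**

Step 1
Reactants: 1 octa-1,7-diene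
Product: 2 9-(oct-7-en-1-yl)-9-borabicyclo[3.3.1]nonane
Conditions: 9-BBN (0.5 M in THF, 1.0 equiv), 1 (4.0 equiv), THF, 0 °C → rt, 3 h; THF and excess 1 stripped in vacuo under Ar, crude 2 used directly
Reagents that add atoms: 9-BBN (9-borabicyclo[3.3.1]nonane), B1C2CCCC1CCC2
Why: Brown hydroboration, in which 9-BBN adds anti-Markovnikov to a terminal alkene and the fourfold excess of the symmetrical diene keeps the second alkene of the mono-adduct largely untouched; no stereocentre is formed.

Step 2
Reactants: 2 9-(oct-7-en-1-yl)-9-borabicyclo[3.3.1]nonane; 3 4-bromo-2-methoxyphenol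
Product: 4 2-methoxy-4-(oct-7-en-1-yl)phenol
Conditions: 2 (1.3 equiv), 3 (1.0 equiv), Pd(OAc)2 (3 mol %), SPhos (6 mol %), K3PO4 (3 M aq, 3.5 equiv), THF, 65 °C, 12 h; aq NH4Cl work-up
Reagents that add atoms: none
Why: B-alkyl Suzuki–Miyaura coupling, in which the hydroxyborate of 2 transfers only its primary alkyl group, the electron-rich biarylphosphine allows oxidative addition to the electron-rich bromophenol (the free OH only consumes extra base) and reductive elimination outruns β-hydride elimination, leaving the remote terminal alkene intact; no stereocentre is formed.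

Step 3
Reactants: 4 2-methoxy-4-(oct-7-en-1-yl)phenol; 5 2,6-dihydroxybenzaldehyde
Product: 6 1-(2,6-dihydroxyphenyl)-9-(4-hydroxy-3-methoxyphenyl)nonan-1-one
Conditions: 5 (1.0 equiv), 4 (1.5 equiv, excess recovered), [Rh(cod)Cl]2 (2.5 mol %), bulky BINOL-derived phosphoramidite (MonoPhos type, 10 mol %), K3PO4 (10 mol %), degassed THF, 70 °C, 24 h
Reagents that add atoms: none
Why: Rh(I)-catalysed chelation-assisted intermolecular alkene hydroacylation of a salicylaldehyde, a known reaction class applied here to an untested substrate pair, in which the ortho-phenoxide binds Rh so that aldehyde C–H oxidative addition gives a five-membered acyl-rhodium hydride chelate that resists decarbonylation, and anti-Markovnikov insertion of the unactivated terminal alkene followed by C–C reductive elimination gives the linear ketone with all phenols unprotected; no stereocentre is formed.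

**Compound list**
1 | octa-1,7-diene | C=CCCCCC=C | starting material
2 | 9-(oct-7-en-1-yl)-9-borabicyclo[3.3.1]nonane | C=CCCCCCCB1C2CCCC1CCC2 | intermediate
3 | 4-bromo-2-methoxyphenol | COc1cc(Br)ccc1O | starting material
4 | 2-methoxy-4-(oct-7-en-1-yl)phenol | COc1cc(CCCCCCC=C)ccc1O | intermediate
5 | 2,6-dihydroxybenzaldehyde | O=Cc1c(O)cccc1O | starting material
6 | 1-(2,6-dihydroxyphenyl)-9-(4-hydroxy-3-methoxyphenyl)nonan-1-one | COc1cc(CCCCCCCCC(=O)c2c(O)cccc2O)ccc1O | target

**Totals**
Total step count: 3 (two chromatographic purifications; 2 is telescoped as a crude concentrate).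
Longest linear sequence: 3 steps (1 → 2 → 4 → 6).

**Steps most likely to fail, with fallbacks**

1. Step 3 (hydroacylation). The risks are branched ketone, Rh–H chain-walking of the alkene and decarbonylation of the aldehyde. The fallback builds the ketone by a three-component carbonylative Suzuki–Miyaura coupling; it sets out from 4 and comes back to the route at 6. Alkene 4 is O-benzylated (BnBr, K2CO3, DMF) to 1-(benzyloxy)-2-methoxy-4-(oct-7-en-1-yl)benzene F1. F1 is hydroborated with 9-BBN (THF, rt) to 9-{8-[4-(benzyloxy)-3-methoxyphenyl]octyl}-9-borabicyclo[3.3.1]nonane F2. Purchased 2-iodobenzene-1,3-diol (Oc1cccc(O)c1I) is benzylated (BnBr, K2CO3, acetone) to 1,3-bis(benzyloxy)-2-iodobenzene F3. Borane F2, iodide F3 and CO (1 atm) are coupled (Pd(PPh3)4, K3PO4, dioxane, 50 °C) to 9-[4-(benzyloxy)-3-methoxyphenyl]-1-[2,6-bis(benzyloxy)phenyl]nonan-1-one F4. Hydrogenolysis of the three benzyl ethers (H2 1 atm, Pd/C, EtOAc, rt) gives 6; the doubly hydrogen-bonded aryl ketone and the aryl methyl ether survive.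

2. Step 2 (B-alkyl Suzuki on a free bromophenol). The risk is that the phenoxide slows oxidative addition so that reduction and protodeboronation win. The fallback masks the phenol instead of coupling it free; it sets out from 3 and comes back at 4. Bromophenol 3 is silylated (TIPSCl, imidazole, DMF) to (4-bromo-2-methoxyphenoxy)tri(propan-2-yl)silane F5. F5 is coupled with borane 2 (PdCl2(dppf), K3PO4, THF/DMF/H2O, 60 °C) to [2-methoxy-4-(oct-7-en-1-yl)phenoxy]tri(propan-2-yl)silane F6. TBAF (THF, 0 °C) then returns 4.

3. Step 1 (statistical mono-hydroboration of a symmetrical diene). The risk is the bis-borane, which would give the 1,8-diaryloctane in step 2. The fallback drops the diene and the organoboron reagent altogether; it sets out from 3 and comes back at 4 in one operation, bypassing 1 and 2. Bromophenol 3 undergoes nickel-catalysed reductive cross-electrophile coupling with purchased 8-bromooct-1-ene (C=CCCCCCCBr) under NiI2, 4,4'-di-tert-butyl-2,2'-bipyridine, Zn dust, NaI, pyridine, DMPU, 60 °C; this reaction class tolerates free O–H. No new compound is made on this path (F0).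

**Further compounds**
F1 | step 3 | 1-(benzyloxy)-2-methoxy-4-(oct-7-en-1-yl)benzene | COc1cc(CCCCCCC=C)ccc1OCc1ccccc1
F2 | step 3 | 9-{8-[4-(benzyloxy)-3-methoxyphenyl]octyl}-9-borabicyclo[3.3.1]nonane | COc1cc(CCCCCCCCB2C3CCCC2CCC3)ccc1OCc1ccccc1
F3 | step 3 | 1,3-bis(benzyloxy)-2-iodobenzene | Ic1c(OCc2ccccc2)cccc1OCc1ccccc1
F4 | step 3 | 9-[4-(benzyloxy)-3-methoxyphenyl]-1-[2,6-bis(benzyloxy)phenyl]nonan-1-one | COc1cc(CCCCCCCCC(=O)c2c(OCc3ccccc3)cccc2OCc2ccccc2)ccc1OCc1ccccc1
F5 | step 2 | (4-bromo-2-methoxyphenoxy)tri(propan-2-yl)silane | COc1cc(Br)ccc1O[Si](C(C)C)(C(C)C)C(C)C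
F6 | step 2 | [2-methoxy-4-(oct-7-en-1-yl)phenoxy]tri(propan-2-yl)silane | COc1cc(CCCCCCC=C)ccc1O[Si](C(C)C)(C(C)C)C(C)C
F0 | step 1 | none | none
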